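- The ratio that tests your hunch that target helps is noon over autumn. From one charge of 0.250 M starting material, the noon run, which also starts with 0.120 M target, makes target at 0.00100 M s⁻¹ over its first 60 s, and the autumn run at 7.90 × 10⁻⁴ M s⁻¹, so noon is faster by a factor of 1.27.

| flask | starting material | target | time |
|---|---|---|---|
| autumn | 0.250 M |  |  |
| noon | 0.250 M | 0.120 M |  |
| midnight | 0.500 M |  |  |
| dusk | 0.870 M |  | 150 s |

| run | time / s | [target] / M |
|---|---|---|
| autumn run | 6.0 | 0.0061 |
| autumn run | 9.5 | 0.0066 |
| autumn run | 15 | 0.0088 |
| autumn run | 24 | 0.0208 |
| autumn run | 38 | 0.0283 |
| autumn run | 60 | 0.0474 |
| autumn run | 95 | 0.0723 |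
| autumn run | 150 | 0.1116 |
| noon run | 6.0 | 0.1272 |
| noon run | 9.5 | 0.1282 |
| noon run | 15 | 0.1360 |
| noon run | 24 | 0.1447 |
| noon run | 38 | 0.1595 |
| noon run | 60 | 0.1802 |
| noon run | 95 | 0.2152 |
| noon run | 150 | 0.2608 |
| midnight run | 6.0 | 0.0067 |
| midnight run | 9.5 | 0.0116 |
| midnight run | 15 | 0.0213 |
| midnight run | 24 | 0.0325 |
| midnight run | 38 | 0.0495 |
| midnight run | 60 | 0.0820 |
| midnight run | 95 | 0.1306 |
| midnight run | 150 | 0.2108 |

(scatter of a reading: 0.002 M)

- Overall: starting material -> target.
- Constant volume, constant temperature.
- What is held in complexes is read along with the free species.
- An order is taken over about fifteen percent of the charge, up and down.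

1. order of the initial rate in [starting material], near the charge of the autumn run, the rate being that where two percent of its starting material are target (one fixed amount of target, the same in the runs compared)
2. target in the dusk run at 150 s, as a share of the starting material charged
3. which of these the readings show (the product binds the substrate / the product speeds the reaction / nothing beyond the main steps / two substrates go astray together)

- I want that ratio as an amount. Over that window, target stands on average at 0.150 M in the noon run and 0.0237 M in the autumn run.
- I draw a straight line of rate against target through these two points, and it gives 0.444 M as the even amount: the amount of target at which the path through target (autocatalysis) runs as fast as the path without it. This is a rough reading, since it rests on a small difference between readings with a scatter of 0.002 M.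
- The forecast gives an order of 0.85, a dusk share of 41% and the verdict: the product speeds the reaction. Its ground is in its own words: “Adding target at the start (noon) raises the early rate”.
- I have no separate share for the dusk run, so I split the forecast's. Its share means 0.357 M target at 150 s, and the midpoint of that climb over the even amount gives a lift of 1.40. My own reckoning then puts the plain path at about 29.3% of the charge, and target's help makes up the rest.
- The simulation gives an order of 0.77, a dusk share of 41.4% and the verdict: the product speeds the reaction.

    2 starting material ⇌ substrate dimer, settled at all times (1.430 M⁻¹)
    starting material → target (0.004580 s⁻¹)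
    starting material + target → 2 target (0.01460 M⁻¹ s⁻¹)

- The forecast would fail if target did not feed the reaction, and a simulated dusk run shows this. Without the passing of starting material and target into two target, the dusk share falls from 41.4% to 28.6%, a loss of 13 percentage points. The even amount reads the same gap: the dusk run holds 0.360 M target at 150 s, and the midpoint of that climb gives a lift of 1.41, which takes 41.4% down to 29.4%, against the simulated 28.6%.

The runs are calculated from invented constants; the scatter is artificial.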